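# Route to (2R,3S)-2-(13-acetoxytridecyl)-4-methylidene-5-oxooxolane-3-carboxylic acid (14)

## Analysis of the target

- The target 14 is a γ-butyrolactone, numbered here O1, C2, C3, C4, C5. C2 carries a 13-acetoxytridecyl chain, C3 a free carboxylic acid, C4 an exocyclic methylene, and C5 is the lactone carbonyl.
- There are two adjacent stereocentres, C2 (R) and C3 (S). Their substituents lie on opposite faces of the ring (trans). The chain has no further stereocentre.
- Three groups restrict the reagents. The α-methylene lactone is a Michael acceptor, and because H–C3 is allylic and α to a carboxyl, base moves the double bond into the ring and destroys C3. The primary acetate is cleaved by alkoxides. The free acid excludes most enolate methods.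
- The ring is easy to close. The hard part is to set two vicinal centres in absolute terms on a molecule that otherwise has only a waxy chain.
- A second difficulty is the order of events: the methylene and the acetate must each survive the chemistry that installs the other.
- The plan rests on one feature. C2 is a carbinol carbon bonded directly to C3, and C3 bears a carboxyl. If C2 is taken back to a ketone, C3 sits between two carbonyl groups and racemises by enolisation, so one stereoselective reduction of a racemate can fix both centres.
- C4 and C5 are then an acetic ester arm on C3, which closes the lactone onto the new C2 hydroxyl.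

## Retrosynthetic reasoning

**14 back to 13.** The acetyl–oxygen bond at the chain end is cut first, so it is formed last. The carboxylation needed for the methylene group uses a basic magnesium alkoxide reagent above 100 °C, and a primary acetate would be transesterified there. The hydroxy acid 13 is therefore the last intermediate. The forward step must acetylate a primary alcohol next to a free acid without base, because base would isomerise the methylene lactone.

**13 back to 10, through 12 and 11.** The exocyclic carbon on C4 is removed. The alkene is traced to the Mannich adduct 12 and to the malonic-type diacid 11, and the extra carboxyl on C4 is then cut off to give the saturated lactone acid 10. The methylene is introduced late because it is the most fragile part of the ring. This sequence is chosen because it uses the C3 carboxyl as it stands, with no protection. The forward steps must carboxylate C4 and no other position, and must leave C2 and C3 untouched.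

**10 back to 9.** The O1–C5 bond is cut, which opens the lactone to a γ-hydroxy methyl ester. In the same retrosynthetic move the C3 acid becomes a tert-butyl ester and the chain alcohol a silyl ether. The two esters are chosen to differ: the methyl ester is the one that lactonises, and the tert-butyl ester on the stereocentre is removed by acid, so no saponification threatens C3. One acid treatment of the hydroxy diester 9 then does three jobs. The silyl ether replaces an acetate because an acetate would not survive the carboxylation of 10, and the silyl group costs no extra step.

**9 back to 8.** The C2–H bond is cut, which returns the carbinol to the ketone of the racemic acylsuccinate 8. This is the only place in the molecule where a carbonyl flanks an acidic stereocentre. A single catalytic reduction can therefore set both centres from a racemate, without chiral pool material or an auxiliary. The forward reaction must pick one of four stereoisomers while the α-centre of 8 keeps equilibrating.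

**8 back to 6 and 7.** The C3–C4 bond is cut. The acetic ester arm comes from methyl bromoacetate 7, and the nucleophile is the enolate of the 3-oxo ester 6. The cut is made here because the carbon between the two carbonyls of 6 is the most acidic site, so the alkylation needs no directing group.

**6 back to 3 and 4, through 5.** The bond between the ketone carbon (future C2) and the future C3 is cut. The acid 3 acylates Meldrum's acid 4 to give the acyl derivative 5. Thermal fragmentation of 5 in a tertiary alcohol then gives the tert-butyl 3-oxo ester 6 directly, with the ester group that the later acid step needs.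

**3 back to 2 and 1.** The acid 3 comes from the alcohol 2 by oxidation, and 2 from the symmetrical diol 1 by protection of one of its two equivalent hydroxyls. The diol supplies all fourteen chain carbons in one commercial piece.

## Alternatives that were turned down

**Alternative 1:** The ring bond C3–C4 is traced to a cyclopropanation of a furan, and the lactone arises later when the cyclopropane is opened.
- Forward key step: methyl furan-2-carboxylate A1 and ethyl diazoacetate A2 react under CuOTf (monovalent copper) with a chiral bis(oxazoline) to give the bicyclic diester A3. The carbene carbon becomes C4. Its bond to the future C3 is kept. Its second bond, to the carbon that ends as the C3 carboxyl, is broken again after ozonolysis, addition of a chain nucleophile to the freed aldehyde, and base-induced ring opening with lactonisation.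
- For it: a catalytic asymmetric step with a dependable sense of induction, a crystalline intermediate A3 that can be enriched, and a fragmentation that gives 2,3-trans lactones by thermodynamic preference.
- Against it here: A3 holds four ring atoms and nothing of the C13 chain. The route still needs ozonolysis, a diastereoselective addition of a functionalised long-chain organometallic (or allylation followed by chain extension), the fragmentation, an aldehyde-to-acid oxidation and the same methylenation. The base used for the fragmentation would not spare a chain acetate. A diazo compound must be handled on scale.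
- Comparison: it is stronger on certainty of absolute configuration, since the enzymatic reduction needs a screen. The chosen route offers a complete skeleton after two C–C bond formations and both centres from one step, in about half the operations.

**Alternative 2:** C2–C3 and C4–C5 are cut together, which leads to a four-membered ketone in which C2 and C5 are still bonded. That bond is temporary and is later opened by Baeyer–Villiger insertion of O1. A phenyl group stands in for the carboxyl.
- Forward key step: the amide A4 is activated with Tf2O and a hindered pyridine base to a keteniminium ion, which adds to styrene A5 in a stepwise [2+2] process. Hydrolysis gives the cyclobutanone A6. The cycloaddition forms only C2–C3 and C4–C5; the C2–C5 bond is inherited from A4.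
- For it: the fastest assembly of all ring carbons together with the full chain, a trans arrangement from the cycloaddition, a Baeyer–Villiger step that migrates the more substituted carbon with retention, and tolerance of the acetate.
- Against it here: A4 and A5 are achiral, so A6 is racemic unless the amide nitrogen carries a chiral amine, whose induction for a long-chain substituent is uncertain. The phenyl ring must be degraded to a carboxyl with RuCl3/NaIO4. The methylenation still follows.
- Comparison: it is equal or better in step count up to the lactone acid, and it avoids aqueous biocatalysis of a waxy substrate. The chosen route offers catalyst-controlled absolute configuration without an auxiliary and without arene degradation.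

**Alternative 3:** The cuts are C4–C5 and C5–O1. The lactone carbonyl is taken out as CO, and the methylene carbon is the terminus of an alkyne.
- Forward key step: the anti homopropargylic alcohol A7 is carbonylated under PdCl2 (divalent palladium), SnCl2 and PPh3. An alkoxycarbonyl–palladium species adds across the triple bond in a 5-exo mode, and protonolysis releases the α-methylene lactone A8. Desilylation and oxidation of the primary alcohol to the acid would finish.
- For it: the methylene lactone is made directly under neutral conditions. No hot basic carboxylation is needed, and the chain acetate can be carried from the start. On this point the alternative is clearly stronger than the chosen route, which must add the acetate last.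
- Against it here: the stereochemical problem is moved into A7, whose two centres need a stoichiometric chiral allenylmetal reagent and a long-chain aldehyde. After the carbonylation, the CH2OH group on C3 must pass through an aldehyde whose α-hydrogen is allylic and α to a carbonyl, which invites double-bond migration or epimerisation. CO under pressure and a tin co-catalyst are needed.
- Comparison: the chosen route keeps C3 at the carboxyl oxidation level throughout and sets both centres catalytically from a racemate made from bulk chemicals.

Key step: step 5

## Route

Remarks on the chemistry:
- The ketoreductase is taken from a screening panel; the route assumes that one member gives the required isomer.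
- The configuration at C4 of 11 and 12 is not controlled and does not matter, because C4 ends trigonal.

Step 1
Reactants: 1 tetradecane-1,14-diol
Product: 2 14-{[tert-butyl(dimethyl)silyl]oxy}tetradecan-1-ol
Conditions: TBSCl (1.0 equiv), imidazole (1.2 equiv), 1 in excess (3 equiv, recovered), THF/DMF, 0 °C to rt
Reagents that add atoms: tert-butyldimethylsilyl chloride, CC(C)(C)[Si](C)(C)Cl
Why: Imidazole-mediated silylation of a primary alcohol; the two hydroxyls of 1 are equivalent and remote, so an excess of the diol favours the mono-ether, and the far more polar diol is recovered for reuse.

Step 2
Reactants: 2 14-{[tert-butyl(dimethyl)silyl]oxy}tetradecan-1-ol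
Product: 3 14-{[tert-butyl(dimethyl)silyl]oxy}tetradecanoic acid
Conditions: TEMPO (0.2 equiv), PhI(OAc)2 (2.2 equiv), MeCN/CH2Cl2/aq. KH2PO4–K2HPO4 buffer pH 7, rt
Reagents that add atoms: water, O
Why: Oxoammonium (TEMPO) oxidation of the primary alcohol to the aldehyde, whose hydrate is oxidised again to the acid; the silyl ether is inert at buffered neutral pH and nothing else in 2 is oxidisable.

Step 3
Reactants: 3 14-{[tert-butyl(dimethyl)silyl]oxy}tetradecanoic acid; 4 Meldrum's acid (2,2-dimethyl-1,3-dioxane-4,6-dione)
Product: 6 tert-butyl 16-{[tert-butyl(dimethyl)silyl]oxy}-3-oxohexadecanoate, via acyl Meldrum's acid 5 (not isolated)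
Conditions: DCC (1.1 equiv), DMAP (1.5 equiv), CH2Cl2, 0 °C to rt; filter, cold aq. KHSO4 wash; then t-BuOH, toluene, 90 °C
Reagents that add atoms: tert-butanol, CC(C)(C)O
Why: Carbodiimide-mediated C-acylation of Meldrum's acid gives the enolised acyl derivative 5; on heating, 5 undergoes cycloreversion to an acylketene with loss of acetone and CO2, and tert-butanol adds to the ketene (Meldrum's acid synthesis of 3-oxo esters).

Step 4
Reactants: 6 tert-butyl 16-{[tert-butyl(dimethyl)silyl]oxy}-3-oxohexadecanoate; 7 methyl bromoacetate
Product: 8 1-tert-butyl 4-methyl 2-(14-{[tert-butyl(dimethyl)silyl]oxy}tetradecanoyl)butanedioate (racemic)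
Conditions: K2CO3 (1.5 equiv), 7 (1.0 equiv, added slowly), acetone, rt to 50 °C
Reagents that add atoms: none
Why: SN2 C-alkylation of the stabilised enolate of the 3-oxo ester by an activated primary bromide; a second alkylation is slow because the remaining α-hydrogen is tertiary and shielded by the tert-butyl ester, and the new centre (future C3) is deliberately formed racemic.

Step 5
Reactants: 8 1-tert-butyl 4-methyl 2-(14-{[tert-butyl(dimethyl)silyl]oxy}tetradecanoyl)butanedioate (racemic)
Product: 9 1-tert-butyl 4-methyl (2S)-2-[(1R)-14-{[tert-butyl(dimethyl)silyl]oxy}-1-hydroxytetradecyl]butanedioate
Conditions: ketoreductase (panel hit), NADP+ (cat.), glucose dehydrogenase, D-glucose (1.5 equiv), KH2PO4–K2HPO4 buffer pH 7.0, DMSO (10–20% v/v), 30 °C, pH-stat (NaOH)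
Reagents that add atoms: none
Why: The ketoreductase binds NADPH and one enantiomer of 8 and transfers the dihydronicotinamide hydride to the Si face of the ketone while an active-site tyrosine protonates the oxygen; glucose dehydrogenase re-reduces NADP+ at the expense of glucose. The closest known reaction type is the enzymatic dynamic reductive kinetic resolution of 2-substituted 3-oxo esters. No ring closes in this step; only the C2–H bond is formed. The carbinol centre (future C2, R) is set by the enzyme, which fixes the face of hydride delivery. The neighbouring centre (future C3, S) is set by the enzyme's preference for one enantiomer of 8, combined with fast interconversion of the enantiomers through the enol, since the α-hydrogen lies between ketone and ester (pKa roughly 11 to 13) and exchanges in the buffer. The step needs one of four stereoisomers, which depends on choosing from the panel an enzyme that gives the (2S,1′R) isomer; it needs racemisation faster than reduction of the slow enantiomer, which the doubly activated C–H secures and a pH of 7.5–8 can help; and it needs ketone-over-ester chemoselectivity, which is inherent to this enzyme class. After reduction the α-centre is no longer acidic, so the configuration of 9 is locked. Any 9 that cyclises in the buffer does no harm, because step 6 gives the same lactone.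

Step 6
Reactants: 9 1-tert-butyl 4-methyl (2S)-2-[(1R)-14-{[tert-butyl(dimethyl)silyl]oxy}-1-hydroxytetradecyl]butanedioate
Product: 10 (2R,3S)-2-(13-hydroxytridecyl)-5-oxooxolane-3-carboxylic acid (trans)
Conditions: TFA/CH2Cl2/H2O (10:10:1), 0 °C to rt; evaporate; aq. NaHCO3/THF, rt; then HCl to pH 2
Reagents that add atoms: none
Why: Acid does three things in one pot: tert-butyl ester cleavage by alkyl–oxygen fission, protodesilylation of the primary silyl ether, and 5-exo-trig transesterification of the γ-hydroxy methyl ester to the lactone; all occur at oxygen, silicon or an acyl carbon, so C2 and C3 are untouched and the trans lactone results, and the bicarbonate stage hydrolyses any trifluoroacetate formed at the primary alcohol.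

Step 7
Reactants: 10 (2R,3S)-2-(13-hydroxytridecyl)-5-oxooxolane-3-carboxylic acid
Product: 11 (2R,3S)-2-(13-hydroxytridecyl)-5-oxooxolane-3,4-dicarboxylic acid (C4 not fixed; crude, used at once)
Conditions: MeOMgOCO2Me (2 M in DMF, 20 equiv), 130 °C, N2; then cold 6 M HCl, extraction
Reagents that add atoms: methyl magnesium carbonate (methoxymagnesium methyl carbonate), COC(=O)O[Mg]OC
Why: Carboxylation of the lactone α-position with methyl magnesium carbonate: reversible deprotonation at C4 and capture of CO2 are driven by the stable magnesium chelate of the malonate-type enolate; C3 is already a carboxylate and is not deprotonated, and C2 has no acidic hydrogen, so both centres persist, while the chain alcohol is held as its magnesium alkoxide and returns on acidification.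

Step 8
Reactants: 11 (2R,3S)-2-(13-hydroxytridecyl)-5-oxooxolane-3,4-dicarboxylic acid
Product: 13 (2R,3S)-2-(13-hydroxytridecyl)-4-methylidene-5-oxooxolane-3-carboxylic acid, via Mannich adduct 12 (not isolated)
Conditions: 37% aq. HCHO, PhNHMe, NaOAc, AcOH, rt
Reagents that add atoms: formaldehyde, C=O
Why: Decarboxylative Mannich methylenation: the iminium ion from formaldehyde and N-methylaniline alkylates the enol of the malonic half-acid at C4 to give 12, which fragments with loss of CO2 and N-methylaniline to the exocyclic alkene; the buffered acetic acid medium is not basic enough to move the double bond into the ring or to disturb C3.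

Step 9
Reactants: 13 (2R,3S)-2-(13-hydroxytridecyl)-4-methylidene-5-oxooxolane-3-carboxylic acid
Product: 14 (2R,3S)-2-(13-acetoxytridecyl)-4-methylidene-5-oxooxolane-3-carboxylic acid
Conditions: immobilised Candida antarctica lipase B, vinyl acetate (5 equiv), MTBE, 30 °C; filter
Reagents that add atoms: vinyl acetate, C=COC(C)=O
Why: Lipase-catalysed irreversible transacylation: the active-site serine is acetylated by vinyl acetate and passes the acetyl group to the unhindered primary alcohol, while vinyl alcohol tautomerises to acetaldehyde; the ring carboxyl is secondary and flanked by two substituents, so it is no acyl donor for the enzyme, and the neutral base-free medium leaves the methylene lactone and C3 alone.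

## Compound list

1 | tetradecane-1,14-diol | OCCCCCCCCCCCCCCO | starting material
2 | 14-{[tert-butyl(dimethyl)silyl]oxy}tetradecan-1-ol | CC(C)(C)[Si](C)(C)OCCCCCCCCCCCCCCO | intermediate
3 | 14-{[tert-butyl(dimethyl)silyl]oxy}tetradecanoic acid | CC(C)(C)[Si](C)(C)OCCCCCCCCCCCCCC(=O)O | intermediate
4 | Meldrum's acid (2,2-dimethyl-1,3-dioxane-4,6-dione) | CC1(C)OC(=O)CC(=O)O1 | starting material
5 | 5-(14-{[tert-butyl(dimethyl)silyl]oxy}-1-hydroxytetradecylidene)-2,2-dimethyl-1,3-dioxane-4,6-dione (not isolated) | CC1(C)OC(=O)C(=C(O)CCCCCCCCCCCCCO[Si](C)(C)C(C)(C)C)C(=O)O1 | intermediate
6 | tert-butyl 16-{[tert-butyl(dimethyl)silyl]oxy}-3-oxohexadecanoate | CC(C)(C)OC(=O)CC(=O)CCCCCCCCCCCCCO[Si](C)(C)C(C)(C)C | intermediate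
7 | methyl bromoacetate | COC(=O)CBr | starting material
8 | 1-tert-butyl 4-methyl 2-(14-{[tert-butyl(dimethyl)silyl]oxy}tetradecanoyl)butanedioate, racemic | COC(=O)CC(C(=O)OC(C)(C)C)C(=O)CCCCCCCCCCCCCO[Si](C)(C)C(C)(C)C | intermediate
9 | 1-tert-butyl 4-methyl (2S)-2-[(1R)-14-{[tert-butyl(dimethyl)silyl]oxy}-1-hydroxytetradecyl]butanedioate | COC(=O)C[C@H](C(=O)OC(C)(C)C)[C@H](O)CCCCCCCCCCCCCO[Si](C)(C)C(C)(C)C | intermediate
10 | (2R,3S)-2-(13-hydroxytridecyl)-5-oxooxolane-3-carboxylic acid | C1C(=O)O[C@H](CCCCCCCCCCCCCO)[C@H]1C(=O)O | intermediate
11 | (2R,3S)-2-(13-hydroxytridecyl)-5-oxooxolane-3,4-dicarboxylic acid, C4 not fixed | OC(=O)C1C(=O)O[C@H](CCCCCCCCCCCCCO)[C@H]1C(=O)O | intermediate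
12 | (2R,3S)-2-(13-hydroxytridecyl)-4-{[methyl(phenyl)amino]methyl}-5-oxooxolane-3,4-dicarboxylic acid, C4 not fixed (not isolated) | CN(CC1(C(=O)O)C(=O)O[C@H](CCCCCCCCCCCCCO)[C@H]1C(=O)O)c1ccccc1 | intermediate
13 | (2R,3S)-2-(13-hydroxytridecyl)-4-methylidene-5-oxooxolane-3-carboxylic acid | C=C1C(=O)O[C@H](CCCCCCCCCCCCCO)[C@H]1C(=O)O | intermediate
14 | (2R,3S)-2-(13-acetoxytridecyl)-4-methylidene-5-oxooxolane-3-carboxylic acid | C=C1C(=O)O[C@H](CCCCCCCCCCCCCOC(C)=O)[C@H]1C(=O)O | target

## Step count and least certain steps

Total: 9 steps. Longest linear sequence: 9 steps, from 1 to 14; compounds 4 and 7 are bought.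

**Step 5 (key step).**
- What may go wrong: poor mass transfer of the waxy substrate into the aqueous phase, so that conversion is low.
- Hydride delivery to the other face, or acceptance of the other enantiomer, would lead to one of the three unwanted stereoisomers.
- Racemisation may be too slow, so that conversion stalls near one half.
- Hydrolases in crude enzyme preparations may hydrolyse the methyl ester.
- Fallback, from 8 back to 10: asymmetric hydrogenation of the 3-oxo ester with RuCl2[(R)-BINAP] and H2 in EtOH/CH2Cl2 should set the carbinol as R by the usual sense for 3-oxo esters, without reliable control of the neighbouring centre. This gives 1-tert-butyl 4-methyl (2RS)-2-[(1R)-14-(tert-butyldimethylsilyloxy)-1-hydroxytetradecyl]butanedioate F1.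
- Catalytic PPTS in warm toluene closes the lactone and keeps the tert-butyl ester, giving tert-butyl (2R,3RS)-2-[13-(tert-butyldimethylsilyloxy)tridecyl]-5-oxooxolane-3-carboxylate F2.
- DBU in toluene equilibrates C3, which is α to the ester, to the less crowded trans isomer, tert-butyl (2R,3S)-2-[13-(tert-butyldimethylsilyloxy)tridecyl]-5-oxooxolane-3-carboxylate F3.
- The acid treatment of step 6 then gives 10. The same F2-to-F3 correction also rescues an enzyme that sets the carbinol correctly but the neighbouring centre wrongly.

**Step 7.**
- What may go wrong: incomplete carboxylation, or loss of the new carboxyl during work-up.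
- Prolonged heating with the basic magnesium reagent may cause ring opening by β-elimination, or epimerisation at C3.
- Fallback, from 10 back to 13, replacing steps 7 and 8: LiHMDS (3.3 equiv) in THF at −78 °C forms the carboxylate, alkoxide and lactone enolate. Dimethyl(methylidene)ammonium iodide alkylates C4 to give (2R,3S)-4-[(dimethylamino)methyl]-2-(13-hydroxytridecyl)-5-oxooxolane-3-carboxylic acid F4.
- mCPBA in CH2Cl2 gives (2R,3S)-4-[(dimethylamino)methyl]-2-(13-hydroxytridecyl)-5-oxooxolane-3-carboxylic acid N-oxide F5, which undergoes Cope elimination at room temperature to 13.

**Step 9.**
- What may go wrong: slow acetyl transfer, because the free acid lowers the activity of the lipase.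
- Intermolecular esterification between the acid of one molecule and the alcohol of another may give oligoesters.
- Fallback, from 13 directly to 14: Fischer esterification in glacial acetic acid with catalytic H2SO4 at rt to 40 °C. The ring carboxyl is not activated, and the methylene lactone already tolerates acetic acid in step 8. This fallback makes no new compound (F0).

## Further compounds

F1 | step 5 | 1-tert-butyl 4-methyl (2RS)-2-[(1R)-14-(tert-butyldimethylsilyloxy)-1-hydroxytetradecyl]butanedioate | COC(=O)CC(C(=O)OC(C)(C)C)[C@H](O)CCCCCCCCCCCCCO[Si](C)(C)C(C)(C)C
F2 | step 5 | tert-butyl (2R,3RS)-2-[13-(tert-butyldimethylsilyloxy)tridecyl]-5-oxooxolane-3-carboxylate | C1C(=O)O[C@H](CCCCCCCCCCCCCO[Si](C)(C)C(C)(C)C)C1C(=O)OC(C)(C)C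
F3 | step 5 | tert-butyl (2R,3S)-2-[13-(tert-butyldimethylsilyloxy)tridecyl]-5-oxooxolane-3-carboxylate | C1C(=O)O[C@H](CCCCCCCCCCCCCO[Si](C)(C)C(C)(C)C)[C@H]1C(=O)OC(C)(C)C
F4 | step 7 | (2R,3S)-4-[(dimethylamino)methyl]-2-(13-hydroxytridecyl)-5-oxooxolane-3-carboxylic acid | CN(C)CC1C(=O)O[C@H](CCCCCCCCCCCCCO)[C@H]1C(=O)O
F5 | step 7 | (2R,3S)-4-[(dimethylamino)methyl]-2-(13-hydroxytridecyl)-5-oxooxolane-3-carboxylic acid N-oxide | C[N+](C)([O-])CC1C(=O)O[C@H](CCCCCCCCCCCCCO)[C@H]1C(=O)O
F0 | step 9 | none | none
A1 | alternative 1 | methyl furan-2-carboxylate | COC(=O)c1ccco1
A2 | alternative 1 | ethyl diazoacetate | CCOC(=O)C=[N+]=[N-]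
A3 | alternative 1 | methyl 6-(ethoxycarbonyl)-2-oxabicyclo[3.1.0]hex-3-ene-3-carboxylate, exo ester, single enantiomer | COC(=O)C1=C[C@@H]2[C@@H](C(=O)OCC)[C@@H]2O1
A4 | alternative 2 | 15-(dimethylamino)-15-oxopentadecyl acetate | CN(C)C(=O)CCCCCCCCCCCCCCOC(C)=O
A5 | alternative 2 | styrene | C=Cc1ccccc1
A6 | alternative 2 | (2R,3S)-2-(13-acetoxytridecyl)-3-phenylcyclobutan-1-one (trans) | O=C1C[C@H](c2ccccc2)[C@H]1CCCCCCCCCCCCCOC(C)=O
A7 | alternative 3 | (14R,15R)-15-{[tert-butyl(dimethyl)silyl]oxymethyl}-14-hydroxyheptadec-16-yn-1-yl acetate (anti) | O[C@H](CCCCCCCCCCCCCOC(C)=O)[C@H](C#C)CO[Si](C)(C)C(C)(C)C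
A8 | alternative 3 | (4R,5R)-5-(13-acetoxytridecyl)-4-{[tert-butyl(dimethyl)silyl]oxymethyl}-3-methylideneoxolan-2-one (trans) | C=C1C(=O)O[C@H](CCCCCCCCCCCCCOC(C)=O)[C@H]1CO[Si](C)(C)C(C)(C)C
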